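**Strategy.** Ring B (C5–C10, labdane-type numbering) is read as a cyclohexene retron: the C8 carbinol and C9 side chain hide a C8=C9 alkene, and the equatorial C6 hydroxyl hides a C–B bond. One intramolecular Diels–Alder reaction of an acyclic triene joins C6 to C7 and C5 to C10. It closes ring B by the [4+2] and ring A through the C1–C4 tether, and sets C5, C6 and C10 (trans fusion, angular methyl) under control of the preset quaternary C4. The precursor is an (E)-alkenyl pinacol boronate tethered to a tetrasubstituted 2-(silylmethyl)diene; its allylsilane later delivers the C8 exocyclic methylene, which is hydrated.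

Key step: step 9

Remark: decalin atoms are C1–C10, with C17 the methyl on C8, C18 the CH2O on C4, C19 the methyl on C4, C20 the methyl on C10, and the side chain C11 onwards; α/β refer to the usual drawing with the C10 methyl β. Assumption: the antipode of the bisphosphine in step 3 is chosen by a test run so that the (R)-configured centre results.

Step 1
Reactants: 1 2-methyl-2-vinyloxirane (racemic)
Product: 2 (E)-4-chloro-2-methylbut-2-en-1-ol
Conditions: TiCl4, CH2Cl2, −85 °C; aq. work-up
Reagents that add atoms: titanium tetrachloride, Cl[Ti](Cl)(Cl)Cl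
Why: Lewis-acid activation of the vinyl epoxide and delivery of chloride to the vinyl terminus (SN2'-type 1,4-opening) should give the primary allylic chloride as the (E)-trisubstituted alkene.

Step 2
Reactants: 2 (E)-4-chloro-2-methylbut-2-en-1-ol
Product: 3 (E)-tert-butyl[(4-chloro-2-methylbut-2-en-1-yl)oxy]diphenylsilane
Conditions: TBDPSCl, imidazole, CH2Cl2, 0 °C to rt
Reagents that add atoms: tert-butyl(chloro)diphenylsilane, CC(C)(C)[Si](Cl)(c1ccccc1)c1ccccc1
Why: Imidazole-promoted silylation of the primary alcohol leaves the allylic chloride untouched and gives C18 a bulky, fluoride-labile group.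

Step 3
Reactants: 3 (E)-tert-butyl[(4-chloro-2-methylbut-2-en-1-yl)oxy]diphenylsilane
Product: 4 (R)-tert-butyl[(2-methyl-2-vinylpent-4-en-1-yl)oxy]diphenylsilane
Conditions: allylB(pin), Pd2(dba)3 (cat.), MeO(furyl)BIPHEP (one antipode, cat.), CsF, THF, 60 °C
Reagents that add atoms: allylboronic acid pinacol ester, C=CCB1OC(C)(C)C(C)(C)O1
Why: Palladium-catalysed branch-selective enantioselective allyl–allyl cross-coupling (ionisation, transmetalation, 3,3'-reductive elimination from a bis(allyl)palladium species) forms the C3–C4 bond at the substituted terminus, and the chiral bisphosphine sets the quaternary C4 centre as (R).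

Step 4
Reactants: 5 methyl acetoacetate; 6 (4-bromobut-1-yn-1-yl)trimethylsilane
Product: 7 methyl 2-acetyl-6-(trimethylsilyl)hex-5-ynoate (racemic)
Conditions: NaH, THF/DMF, 0 °C; then 6, NaI (cat.), 60 °C
Reagents that add atoms: none
Why: Acetoacetic ester alkylation of the soft sodium enolate with the primary homopropargylic bromide under iodide catalysis installs C11–C14 with little E2 elimination.

Step 5
Reactants: 7 methyl 2-acetyl-6-(trimethylsilyl)hex-5-ynoate
Product: 8 methyl (E)-3-(tosyloxy)-2-[4-(trimethylsilyl)but-3-yn-1-yl]but-2-enoate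
Conditions: TsCl, N-methylimidazole, Et3N, toluene, 0 °C to rt
Reagents that add atoms: p-toluenesulfonyl chloride, Cc1ccc(S(=O)(=O)Cl)cc1
Why: Stereoselective enol tosylation under non-chelating amine conditions (N-sulfonylimidazolium as tosyl donor) traps the dipole-minimised enolate and should give the (E)-enol tosylate, with the tosyloxy group trans to the ester.

Step 6
Reactants: 4 (R)-tert-butyl[(2-methyl-2-vinylpent-4-en-1-yl)oxy]diphenylsilane; 8 methyl (E)-3-(tosyloxy)-2-[4-(trimethylsilyl)but-3-yn-1-yl]but-2-enoate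
Product: 10 methyl (2E,7R)-7-[(tert-butyldiphenylsilyloxy)methyl]-3,7-dimethyl-2-[4-(trimethylsilyl)but-3-yn-1-yl]nona-2,8-dienoate, via B-alkyl-9-BBN adduct 9 (not isolated)
Conditions: 4, 9-BBN-H (1.0 equiv), THF, 0 °C to rt; then 8, Pd(OAc)2 (cat.), SPhos, aq. K3PO4, THF, 60 °C
Reagents that add atoms: 9-borabicyclo[3.3.1]nonane, [H]B1C2CCCC1CCC2 (boron unit of 9 only)
Why: Anti-Markovnikov hydroboration of the unhindered allyl terminus by 9-BBN (the neopentyl-type vinyl group reacts far more slowly) is followed by a B-alkyl Suzuki–Miyaura coupling with the activated enol tosylate, which proceeds with retention and so fixes the tetrasubstituted C9=C10 geometry with the C20 methyl cis to C8.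

Step 7
Reactants: 10 methyl (2E,7R)-7-[(tert-butyldiphenylsilyloxy)methyl]-3,7-dimethyl-2-[4-(trimethylsilyl)but-3-yn-1-yl]nona-2,8-dienoate
Product: 11 bis[(trimethylsilyl)methyl]carbinol (the ester carbon of 10 converted into C(OH)(CH2SiMe3)2; (E)-alkene and (R)-C4 unchanged)
Conditions: Me3SiCH2MgCl (5 equiv), CeCl3, THF, −78 °C to rt; aq. NaHCO3/NH4Cl work-up, no silica
Reagents that add atoms: (trimethylsilyl)methylmagnesium chloride, C[Si](C)(C)C[Mg]Cl
Why: Double 1,2-addition of the weakly basic, oxophilic (trimethylsilyl)methylcerium reagent to the hindered conjugated ester gives the bis(β-silyl) tertiary carbinol, a masked 2-(silylmethyl)diene that a buffered work-up keeps intact.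

Step 8
Reactants: 11 bis[(trimethylsilyl)methyl]carbinol
Product: 13 triene boronate CH2=C(CH2SiMe3)–C(CH2CH2C≡CSiMe3)=C(CH3)–(CH2)3–C(CH3)(CH2OTBDPS)–CH=CH–B(pin) ((E)-alkenylboronate, C20 methyl cis to C8, (R) at C4), via carbinol alkenylboronate 12 (not isolated)
Conditions: vinylB(pin) (4 equiv), second-generation Hoveyda–Grubbs catalyst (cat.), CH2Cl2, 40 °C; then SiO2, CH2Cl2, rt
Reagents that add atoms: vinylboronic acid pinacol ester, C=CB1OC(C)(C)C(C)(C)O1
Why: Olefin cross-metathesis of the only monosubstituted alkene with the vinylboronate gives the (E)-alkenylboronate while the tetrasubstituted alkene and silyl alkyne stay inert, and the silica-induced Peterson elimination of the β-hydroxysilane unveils the diene only after the ruthenium step.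

Step 9
Reactants: 13 triene boronate
Product: 14 trans-decalin cycloadduct (6α-B(pin), 5α-H, 10β-CH3, 4β-CH3, 4α-CH2OTBDPS, C8=C9 alkene carrying CH2SiMe3 on C8 and the silylbutynyl chain on C9)
Conditions: degassed toluene (0.01 M), BHT, 150–160 °C, sealed tube
Reagents that add atoms: none
Why: This is a thermal, concerted but asynchronous [4+2] cycloaddition (type 1 intramolecular Diels–Alder reaction of a 1,7,9-decatriene) between the 2-(silylmethyl)diene C7=C8–C9=C10 and the (E)-alkenylboronate C5=C6, the closest precedents being Diels–Alder reactions of alkenylboronic esters and intramolecular cycloadditions of 2-(silylmethyl)dienes. Ring B is closed by the cycloaddition itself (bonds C6–C7 and C5–C10), and ring A results as the fused six-membered ring because the four-carbon tether C1–C4 links the diene terminus C10 to the dienophile carbon C5. The trans C5/C10 fusion with the β C10 methyl arises from the transition state with the tether anti (exo) and the boryl group endo, which should be favoured because the alternative syn arrangement pushes the quaternary C4 under the substituted C9 of the diene. The C6 configuration follows from the (E)-geometry of the dienophile through suprafacial addition, so boron ends up cis to H5 and equatorial (α). The absolute sense is set by C4: in the chair-like tether the bulky CH2OTBDPS group should take the pseudo-equatorial site and the C19 methyl the pseudo-axial one next to the C10 methyl, which puts the diene on the face giving 5α-H and 10β-methyl. The step therefore needs exo-tether and π-facial selectivity and must outrun a 1,5-hydrogen shift of the (Z)-methyl diene, for which the boron-lowered LUMO and the silicon-raised HOMO are relied on.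

Step 10
Reactants: 14 trans-decalin cycloadduct
Product: 15 8(17)-ene boronate (exocyclic C8=CH2, 9α-H with the side chain β, 6α-B(pin))
Conditions: CF3CO2H (2 equiv), CH2Cl2, 0 °C, short reaction time; aq. NaHCO3
Reagents that add atoms: none
Why: Acid-induced protodesilylation of the allylsilane (SE2' protonation at C9 with loss of silicon) moves the alkene to the exocyclic C8=C17 position, the proton entering axially on the α face anti to the C10 methyl so that the side chain becomes β-equatorial.

Step 11
Reactants: 15 8(17)-ene boronate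
Product: 16 6α-alcohol (8(17)-ene, 18-OTBDPS, silyl alkyne)
Conditions: NaBO3·4H2O, THF/H2O, rt
Reagents that add atoms: sodium perborate, [Na+].[O-]OB=O
Why: Perborate oxidation of the secondary alkylboronic ester proceeds by 1,2-migration of carbon from boron to oxygen with retention, turning the 6α C–B bond into the 6α hydroxyl.

Step 12
Reactants: 16 6α-alcohol
Product: 17 6α,8α-diol (8β-CH3, 18-OTBDPS, silyl alkyne)
Conditions: Co(acac)2 (cat.), PhSiH3, O2 (1 atm), i-PrOH, rt
Reagents that add atoms: dioxygen, O=O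
Why: Mukaiyama hydration (hydrogen-atom transfer from a cobalt hydride to the 1,1-disubstituted alkene, O2 capture of the tertiary C8 radical, reduction of the peroxide) gives the Markovnikov tertiary alcohol, and the radical should be trapped equatorially on the α face because the axial β approach is blocked by the syn-axial C10 methyl.

Step 13
Reactants: 17 6α,8α-diol
Product: 18 triol alkyne (6α,8α,18-triol with a but-3-ynyl chain on C9)
Conditions: TBAF (3 equiv), THF, rt to 40 °C
Reagents that add atoms: none
Why: Fluoride-mediated desilylation cleaves the silyl ether and the alkynylsilane in one operation without touching a stereocentre.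

Step 14
Reactants: 19 3-methyl-4-oxopentanoic acid (racemic)
Product: 20 3,5-dibromo-3-methyl-4-oxopentanoic acid (racemic)
Conditions: Br2 (2 equiv), CH2Cl2, HBr (cat.), 0 °C to rt
Reagents that add atoms: bromine, BrBr
Why: Acid-catalysed α-bromination of the ketone through its enols occurs first at the more substituted C3 and then at the methyl carbon C5.

Step 15
Reactants: 20 3,5-dibromo-3-methyl-4-oxopentanoic acid
Product: 21 (Z)-5-(bromomethylene)-4-methylfuran-2(5H)-one
Conditions: conc. H2SO4, 100 °C, short reaction time; ice quench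
Reagents that add atoms: none
Why: Acid-mediated cyclodehydration of the γ-keto acid to the enol lactone with loss of HBr across C2/C3 gives the butenolide, the exocyclic bromoalkene settling as the more stable (Z)-isomer with bromine cis to the ring oxygen.

Step 16
Reactants: 18 triol alkyne; 21 (Z)-5-(bromomethylene)-4-methylfuran-2(5H)-one
Product: 23 CNP0126806.1, (5Z)-5-[(2E)-5-[(1R,2R,4S,4aR,5R,8aS)-2,4-dihydroxy-5-(hydroxymethyl)-2,5,8a-trimethyldecahydronaphthalen-1-yl]-3-methylpent-2-en-1-ylidene]-4-methylfuran-2(5H)-one, via alkenylalane 22 (not isolated)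
Conditions: Me3Al (6 equiv), Cp2ZrCl2 (0.5 equiv), CH2Cl2, 0 °C to rt; volatiles removed; then 21, Pd(PPh3)4 (cat.), ZnCl2 (co-catalyst), THF, rt; Rochelle salt work-up
Reagents that add atoms: trimethylaluminium, C[Al](C)C
Why: Negishi zirconium-catalysed carboalumination adds methyl and aluminium syn across the terminal alkyne with methyl on the internal carbon, fixing the (E)-C13=C14 geometry, and the alkenylalane is then cross-coupled (Negishi coupling with zinc co-catalysis) with the bromomethylene butenolide with retention at both alkenes.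

**Compound list**

1 | 2-methyl-2-vinyloxirane (racemic) | CC1(C=C)CO1 | starting material
2 | (E)-4-chloro-2-methylbut-2-en-1-ol | OC/C(C)=C/CCl | intermediate
3 | (E)-tert-butyl[(4-chloro-2-methylbut-2-en-1-yl)oxy]diphenylsilane | CC(C)(C)[Si](OC/C(C)=C/CCl)(c1ccccc1)c1ccccc1 | intermediate
4 | (R)-tert-butyl[(2-methyl-2-vinylpent-4-en-1-yl)oxy]diphenylsilane | C=CC[C@@](C)(CO[Si](c1ccccc1)(c1ccccc1)C(C)(C)C)C=C | intermediate
5 | methyl acetoacetate | CC(=O)CC(=O)OC | starting material
6 | (4-bromobut-1-yn-1-yl)trimethylsilane | C[Si](C)(C)C#CCCBr | starting material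
7 | methyl 2-acetyl-6-(trimethylsilyl)hex-5-ynoate (racemic) | CC(=O)C(CCC#C[Si](C)(C)C)C(=O)OC | intermediate
8 | methyl (E)-3-(tosyloxy)-2-[4-(trimethylsilyl)but-3-yn-1-yl]but-2-enoate | C/C(OS(=O)(=O)c1ccc(C)cc1)=C(/CCC#C[Si](C)(C)C)C(=O)OC | intermediate
9 | B-alkyl-9-BBN adduct of 4 (boron on the terminal carbon of the former allyl group, (R) at C4) | B1(CCC[C@@](C)(CO[Si](c2ccccc2)(c2ccccc2)C(C)(C)C)C=C)C2CCCC1CCC2 | intermediate (not isolated)
10 | methyl (2E,7R)-7-[(tert-butyldiphenylsilyloxy)methyl]-3,7-dimethyl-2-[4-(trimethylsilyl)but-3-yn-1-yl]nona-2,8-dienoate | COC(=O)/C(CCC#C[Si](C)(C)C)=C(\C)CCC[C@@](C)(CO[Si](c1ccccc1)(c1ccccc1)C(C)(C)C)C=C | intermediate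
11 | bis[(trimethylsilyl)methyl]carbinol derived from 10 ((E)-alkene, (R) at C4, vinyl group kept) | OC(C[Si](C)(C)C)(C[Si](C)(C)C)/C(CCC#C[Si](C)(C)C)=C(\C)CCC[C@@](C)(CO[Si](c1ccccc1)(c1ccccc1)C(C)(C)C)C=C | intermediate
12 | carbinol (E)-alkenyl pinacol boronate | OC(C[Si](C)(C)C)(C[Si](C)(C)C)/C(CCC#C[Si](C)(C)C)=C(\C)CCC[C@@](C)(CO[Si](c1ccccc1)(c1ccccc1)C(C)(C)C)/C=C/B1OC(C)(C)C(C)(C)O1 | intermediate (not isolated)
13 | triene boronate: 2-(silylmethyl)diene with C20 methyl cis to C8, (E)-alkenyl-B(pin), (R) at C4 | C=C(C[Si](C)(C)C)/C(CCC#C[Si](C)(C)C)=C(\C)CCC[C@@](C)(CO[Si](c1ccccc1)(c1ccccc1)C(C)(C)C)/C=C/B1OC(C)(C)C(C)(C)O1 | intermediate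
14 | trans-decalin cycloadduct: 6α-B(pin), 5α-H, 10β-CH3, 4β-CH3, 4α-CH2OTBDPS, C8=C9, C8–CH2SiMe3 | C[Si](C)(C)C#CCCC1[C@@]2(C)CCC[C@@](C)(CO[Si](c3ccccc3)(c3ccccc3)C(C)(C)C)[C@@H]2[C@@H](B3OC(C)(C)C(C)(C)O3)CC=1C[Si](C)(C)C | intermediate
15 | 8(17)-ene boronate: exocyclic methylene, 9α-H, 6α-B(pin) | C[Si](C)(C)C#CCC[C@@H]1[C@@]2(C)CCC[C@@](C)(CO[Si](c3ccccc3)(c3ccccc3)C(C)(C)C)[C@@H]2[C@@H](B3OC(C)(C)C(C)(C)O3)CC1=C | intermediate
16 | 6α-alcohol, 8(17)-ene, 18-OTBDPS | C[Si](C)(C)C#CCC[C@@H]1[C@@]2(C)CCC[C@@](C)(CO[Si](c3ccccc3)(c3ccccc3)C(C)(C)C)[C@@H]2[C@@H](O)CC1=C | intermediate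
17 | 6α,8α-diol (8β-CH3), 18-OTBDPS, silyl alkyne | C[Si](C)(C)C#CCC[C@@H]1[C@@]2(C)CCC[C@@](C)(CO[Si](c3ccccc3)(c3ccccc3)C(C)(C)C)[C@@H]2[C@@H](O)C[C@@]1(C)O | intermediate
18 | triol alkyne: (1R,2R,4S,4aR,5R,8aS)-1-(but-3-yn-1-yl)-5-(hydroxymethyl)-2,5,8a-trimethyldecahydronaphthalene-2,4-diol | C#CCC[C@@H]1[C@@]2(C)CCC[C@@](C)(CO)[C@@H]2[C@@H](O)C[C@@]1(C)O | intermediate
19 | 3-methyl-4-oxopentanoic acid (racemic) | CC(CC(=O)O)C(C)=O | starting material
20 | 3,5-dibromo-3-methyl-4-oxopentanoic acid (racemic) | CC(Br)(CC(=O)O)C(=O)CBr | intermediate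
21 | (Z)-5-(bromomethylene)-4-methylfuran-2(5H)-one | CC1=CC(=O)O/C1=C\Br | intermediate
22 | (E)-alkenyl(dimethyl)alane from 18, hydroxyls as dimethylaluminium alkoxides | C[Al](C)/C=C(\C)CC[C@@H]1[C@@]2(C)CCC[C@@](C)(CO[Al](C)C)[C@@H]2[C@@H](O[Al](C)C)C[C@@]1(C)O[Al](C)C | intermediate (not isolated)
23 | CNP0126806.1, (5Z)-5-[(2E)-5-[(1R,2R,4S,4aR,5R,8aS)-2,4-dihydroxy-5-(hydroxymethyl)-2,5,8a-trimethyldecahydronaphthalen-1-yl]-3-methylpent-2-en-1-ylidene]-4-methylfuran-2(5H)-one | CC1=CC(=O)O/C1=C\C=C(/C)CC[C@@H]1[C@@]2(C)CCC[C@@](C)(CO)[C@@H]2[C@@H](O)C[C@@]1(C)O | target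

**Count.** Total: 16 steps. Longest linear sequence: 12 steps (steps 1, 2, 3, 6, 7, 8, 9, 10, 11, 12, 13, 16).

**Steps most likely to fail**

Step 9. The cycloaddition at the doubly substituted diene terminus may be slower than a 1,5-hydrogen shift in the (Z)-methyl diene, and the weakly directing boryl group may give poor exo-tether and π-facial discrimination, so that cis-fused or C4-mismatched decalins form. The fallback replaces substrate control by auxiliary and Lewis-acid control; it sets out from 11 and returns at 14. Cross-metathesis of 11 with (S)-3-acryloyl-4-benzyloxazolidin-2-one (second-generation Hoveyda–Grubbs catalyst) should give the carbinol imide F1, and silica gel (Peterson elimination) the trienimide F2. Me2AlCl in CH2Cl2 at −30 °C should then promote an endo-selective cycloaddition on the Cα-Si face left open by the chelated (S)-auxiliary, giving the imide cycloadduct F3. LiOH/H2O2 would cleave the auxiliary to the 6α-carboxylic acid F4, and N-hydroxyphthalimide with DIC would give the redox-active ester F5. Copper-catalysed decarboxylative borylation (Cu(acac)2, B2pin2, LiOH·H2O, MgCl2) should deliver boron to the C6 radical from the unhindered α face and so return 14.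

Step 8. Metathesis at the vinyl group on the quaternary carbon may stall, and premature Peterson elimination would expose the diene to the ruthenium carbene. The fallback builds the alkenylboronate by carbonyl olefination; it sets out from 11 and returns at 13. Dihydroxylation of the only unhindered alkene of 11 (OsO4 cat., NMO) should give the diol F6, and NaIO4 cleavage (buffered) the α-quaternary aldehyde F7. A Takai–Utimoto-type boron olefination (CrCl2, Cl2CHB(pin), LiI, THF) should give the (E)-alkenylboronate 12, which silica gel converts to 13 as in step 8.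

Step 16. Carbometalation of the poly-aluminated triol may be incomplete, and residual methylaluminium species may transfer methyl to, or open, the bromobutenolide during the coupling. The fallback builds the lactone last under amine-base conditions; it sets out from 18 and returns at 23. Carboalumination of 18 as in step 16 followed by iodinolysis (I2, THF, −30 °C) should give the (E)-alkenyl iodide F8. Sonogashira coupling with ethynyltrimethylsilane (PdCl2(PPh3)2, CuI, Et3N) should give the silyl enyne F9, and K2CO3/MeOH the terminal enyne F10. (Z)-3-Iodobut-2-enoic acid F11 would be made from but-2-ynoic acid (NaI, AcOH, 110 °C). Its tandem Sonogashira coupling and 5-exo-dig lactonisation with F10 (PdCl2(PPh3)2, CuI, Et3N, MeCN, rt) should give the (Z)-ylidene butenolide 23.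

**Further compounds**

F1 | step 9 | carbinol imide, (S)-4-benzyl-3-[(E)-enoyl]oxazolidin-2-one derived from 11 | OC(C[Si](C)(C)C)(C[Si](C)(C)C)/C(CCC#C[Si](C)(C)C)=C(\C)CCC[C@@](C)(CO[Si](c1ccccc1)(c1ccccc1)C(C)(C)C)/C=C/C(=O)N1[C@@H](Cc2ccccc2)COC1=O
F2 | step 9 | trienimide (2-(silylmethyl)diene tethered to the (E)-enoyl oxazolidinone) | C=C(C[Si](C)(C)C)/C(CCC#C[Si](C)(C)C)=C(\C)CCC[C@@](C)(CO[Si](c1ccccc1)(c1ccccc1)C(C)(C)C)/C=C/C(=O)N1[C@@H](Cc2ccccc2)COC1=O
F3 | step 9 | imide cycloadduct (6α-acyl oxazolidinone trans-decalin) | C[Si](C)(C)C#CCCC1[C@@]2(C)CCC[C@@](C)(CO[Si](c3ccccc3)(c3ccccc3)C(C)(C)C)[C@@H]2[C@@H](C(=O)N3[C@@H](Cc4ccccc4)COC3=O)CC=1C[Si](C)(C)C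
F4 | step 9 | 6α-carboxylic acid | C[Si](C)(C)C#CCCC1[C@@]2(C)CCC[C@@](C)(CO[Si](c3ccccc3)(c3ccccc3)C(C)(C)C)[C@@H]2[C@@H](C(=O)O)CC=1C[Si](C)(C)C
F5 | step 9 | N-hydroxyphthalimide ester of F4 | C[Si](C)(C)C#CCCC1[C@@]2(C)CCC[C@@](C)(CO[Si](c3ccccc3)(c3ccccc3)C(C)(C)C)[C@@H]2[C@@H](C(=O)ON3C(=O)c4ccccc4C3=O)CC=1C[Si](C)(C)C
F6 | step 8 | 1,2-diol from the vinyl group of 11 (epimers at the new carbinol) | OC(C[Si](C)(C)C)(C[Si](C)(C)C)/C(CCC#C[Si](C)(C)C)=C(\C)CCC[C@@](C)(CO[Si](c1ccccc1)(c1ccccc1)C(C)(C)C)C(O)CO
F7 | step 8 | α-quaternary aldehyde (C5 aldehyde) | OC(C[Si](C)(C)C)(C[Si](C)(C)C)/C(CCC#C[Si](C)(C)C)=C(\C)CCC[C@@](C)(CO[Si](c1ccccc1)(c1ccccc1)C(C)(C)C)C=O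
F8 | step 16 | (E)-alkenyl iodide triol | I/C=C(\C)CC[C@@H]1[C@@]2(C)CCC[C@@](C)(CO)[C@@H]2[C@@H](O)C[C@@]1(C)O
F9 | step 16 | (E)-silyl enyne triol | C[Si](C)(C)C#C/C=C(\C)CC[C@@H]1[C@@]2(C)CCC[C@@](C)(CO)[C@@H]2[C@@H](O)C[C@@]1(C)O
F10 | step 16 | (E)-terminal enyne triol | C#C/C=C(\C)CC[C@@H]1[C@@]2(C)CCC[C@@](C)(CO)[C@@H]2[C@@H](O)C[C@@]1(C)O
F11 | step 16 | (Z)-3-iodobut-2-enoic acid | C/C(I)=C/C(=O)O
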